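## Retrosynthetic overview

1. The 15-membered macrocycle is closed last by forming the aryl–C1 bond: macrocyclising ortho-C-allylation of the free phenoxide by the C1 allylic bromide (proposed new step).
2. C1 comes from CO (formylation of the C2 enol triflate). The C9–C10 epoxide is made by ent-Shi epoxidation while the ring alkene is still an inert enol triflate.
3. Ring stereocentres C6/C7 come from CBS desymmetrisation of a 2,2-disubstituted cyclohexane-1,3-dione, then invertive Appel bromination; the C3 methyl comes from enolate methylation.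
4. C7–C8 is made by Tsuji–Trost allylation of 2-methylcyclohexane-1,3-dione with a geranyl-acetate-derived allylic acetate.
5. The C13-bromo/C14 tertiary ester comes from ent-Shi epoxidation of geranyl acetate, SN2 bromide opening and acylation with silyl-protected 4-hydroxybenzoic anhydride. Ring order: cyclohexane (purchased) → oxirane → macrocycle.

Assumption: the SMILES is taken literally (C26H34Br2O4, one CH2 between the ring quaternary carbon and the epoxide). Locants: C1 benzylic CH2; C2=C3(Me) ring alkene; C4, C5; C6 ring CHBr; C7 ring C(Me); C8 CH2; C9/C10(Me) epoxide; C11, C12; C13 CHBr; C14 CMe2–O. Target = (6S,7S,9S,10S,13R), ring Br cis to the C7 methyl, trans epoxide.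

## Route

Step 1
Reactants: 1 geranyl acetate
Product: 2 (6S)-6,7-epoxygeranyl acetate
Conditions: ent-Shi ketone (L-fructose-derived, 30 mol%), Oxone, K2CO3, Bu4NHSO4, MeCN/DMM/aq. borate buffer pH 10.5, 0 °C
Reagents that add atoms: Oxone (potassium peroxymonosulfate), [K+].[O-]S(=O)(=O)OO
Why: Shi asymmetric epoxidation attacks only the electron-rich 6,7-alkene (the 2,3-alkene is deactivated by the allylic acetate), and the mirror-image catalyst of the D-fructose ketone (which gives R epoxides) gives the (S)-epoxide that fixes C13 before its planned inversion.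

Step 2
Reactants: 2 (6S)-6,7-epoxygeranyl acetate
Product: 3 (2E,6R)-6-bromo-7-hydroxy-3,7-dimethyloct-2-en-1-yl acetate
Conditions: Li2NiBr4, THF, 0 °C → rt; aq. NH4Cl
Reagents that add atoms: dilithium tetrabromonickelate, [Li+].[Li+].Br[Ni-2](Br)(Br)Br
Why: Regioselective SN2 epoxide opening by soft bromide at the less substituted carbon with inversion gives the (13R) secondary bromide and the tertiary alcohol.

Step 3
Reactants: 4 4-hydroxybenzoic acid
Product: 5 4-[(triisopropylsilyl)oxy]benzoic acid
Conditions: TIPSCl (2.2 equiv), imidazole, DMF, rt; then K2CO3, THF/MeOH/H2O, rt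
Reagents that add atoms: TIPSCl, CC(C)[Si](Cl)(C(C)C)C(C)C
Why: Silylation of phenol and acid followed by selective hydrolysis of the labile silyl ester (protecting-group step; aryl TIPS survives the later enolate, hydride and Oxone steps and is removed by fluoride).

Step 4
Reactants: 5 4-[(triisopropylsilyl)oxy]benzoic acid (2 equiv)
Product: 6 4-[(triisopropylsilyl)oxy]benzoic anhydride
Conditions: DCC (0.5 equiv), CH2Cl2, 0 °C → rt
Reagents that add atoms: none
Why: Carbodiimide dehydration gives the symmetric anhydride needed for Lewis-acid acyl transfer.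

Step 5
Reactants: 3 bromohydrin acetate; 6 anhydride
Product: 7 (3R,6E)-8-acetoxy-3-bromo-2,6-dimethyloct-6-en-2-yl 4-(TIPSO)benzoate
Conditions: 6 (1.5 equiv), Bi(OTf)3 (5 mol%), CH2Cl2, 0 °C → rt
Reagents that add atoms: none
Why: Bi(OTf)3-catalysed acylation of a tertiary alcohol by an anhydride works on hindered carbinols under non-basic conditions, so the bromohydrin cannot re-close to the epoxide and C13 is untouched.

Step 6
Reactants: 7 allylic acetate; 8 2-methylcyclohexane-1,3-dione
Product: 9 2-methyl-2-(side chain)cyclohexane-1,3-dione (C7–C8 bond formed, 8E retained)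
Conditions: 8, NaH (1.0 equiv), THF, 0 °C; then 7, Pd(PPh3)4 (5 mol%), 45 °C
Reagents that add atoms: none
Why: Tsuji–Trost allylic alkylation: the soft dione enolate attacks the unhindered CH2 terminus of the π-allylpalladium (linear, E retained; O-allylation reverts under Pd(0)), creating the still-prochiral quaternary C7.

Step 7
Reactants: 9 dione
Product: 10 (6R,7R)-ketol (C6–OH cis to the C8 side chain; C2 ketone retained)
Conditions: (S)-2-methyl-CBS-oxazaborolidine (30 mol%), catecholborane, toluene, −60 °C
Reagents that add atoms: none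
Why: CBS desymmetrising reduction: with the quaternary carbon as the large group the (S)-catalyst gives the (R)-carbinol and hydride enters anti to the bulkier side chain, so one diastereotopic carbonyl is reduced and C7 and C6 are set together.

Step 8
Reactants: 10 ketol
Product: 11 (6S,7S)-bromo ketone (C6–Br trans to the side chain, cis to the C7 methyl)
Conditions: CBr4, P(n-Oct)3, toluene, 70 °C
Reagents that add atoms: carbon tetrabromide, BrC(Br)(Br)Br
Why: Appel bromination displaces the oxyphosphonium by SN2 with inversion to give the target C6 configuration; the quaternary C7 has no α-hydrogen, so E1cB loss toward the ketone is impossible.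

Step 9
Reactants: 11 bromo ketone
Product: 12 C3-methyl ketone (C3 epimer mixture)
Conditions: LDA (1.05 equiv), THF, −78 °C; MeI, DMPU, −78 → −40 °C
Reagents that add atoms: iodomethane, CI
Why: Kinetic lithium enolate alkylation is regiospecific because C3 is the only enolisable position, and the C3 configuration is irrelevant since C3 becomes sp2.

Step 10
Reactants: 12 methyl ketone
Product: 13 C2=C3 enol triflate
Conditions: KHMDS, THF, −78 °C; PhNTf2, −78 → 0 °C
Reagents that add atoms: N-phenyl-bis(trifluoromethanesulfonimide), O=S(=O)(N(c1ccccc1)S(=O)(=O)C(F)(F)F)C(F)(F)F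
Why: Enol triflate formation from the only possible enolate gives the tetrasubstituted C2=C3 triflate regiospecifically.

Step 11
Reactants: 13 enol triflate
Product: 14 (9S,10S)-epoxy enol triflate
Conditions: ent-Shi ketone (30 mol%), Oxone, K2CO3, Bu4NHSO4, MeCN/DMM/aq. borate buffer pH 10.5, 0 °C
Reagents that add atoms: Oxone, [K+].[O-]S(=O)(=O)OO
Why: Shi asymmetric epoxidation: the electron-poor enol triflate is inert, so only the E-trisubstituted C9=C10 alkene reacts, and the ent-catalyst sets the (9S,10S) trans-epoxide under reagent control.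

Step 12
Reactants: 14 epoxy enol triflate
Product: 15 C1 enal (2-formyl cyclohexene)
Conditions: Pd(OAc)2 (10 mol%), dppp, CO (1 atm), Et3SiH, Et3N, DMF, 70 °C
Reagents that add atoms: carbon monoxide, [C-]#[O+]
Why: Pd-catalysed reductive carbonylation (formylation) of a vinyl triflate tolerates the hindered tetrasubstituted triflate because CO insertion is sterically undemanding, and it installs C1.

Step 13
Reactants: 15 enal
Product: 16 C1 allylic alcohol
Conditions: NaBH4, CeCl3·7H2O, MeOH/THF, −40 °C
Reagents that add atoms: none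
Why: Luche reduction gives clean 1,2-reduction of the enal without touching the aryl ester, epoxide or bromides.

Step 14
Reactants: 16 allylic alcohol
Product: 17 free phenol allylic alcohol
Conditions: TBAF, AcOH, THF, 0 °C
Reagents that add atoms: none
Why: Fluoride cleavage of the aryl silyl ether, buffered with acetic acid so the epoxide and bromides never see basic fluoride.

Step 15
Reactants: 17 phenol allylic alcohol
Product: 18 C1 allylic bromide (free phenol)
Conditions: CBr4, PPh3, 2,6-lutidine, CH2Cl2, −20 °C; used crude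
Reagents that add atoms: carbon tetrabromide, BrC(Br)(Br)Br
Why: Appel bromination of the primary allylic alcohol at low temperature; the phenol does not react and lutidine buffers HBr to protect the epoxide.

Step 16
Reactants: 18 allylic bromide phenol
Product: 19 target (CID46880797)
Conditions: NaH (1.05 equiv), toluene, 0.5 mM (syringe-pump addition), 25 → 60 °C
Reagents that add atoms: none
Why: Proposed new method: macrocyclising ortho-C-allylation of a sodium phenoxide, in which the tight, O-shielded Na-phenoxide ion pair in non-polar toluene lets Na+ assist bromide departure in a six-centre SN2 transition state at the primary C1 (SN2′ at the hindered C3 is disfavoured), the para position is blocked by the ester and both ortho positions are equivalent, the dienone tautomerises irreversibly to the phenol, and the competing O-alkylation would require a 17-membered para-bridged ether; the closest known reaction is the intermolecular ortho-C-prenylation/geranylation of alkali phenoxides, including 4-hydroxybenzoate esters, with allylic bromides in non-polar solvents, which has not been used to close a macrocycle.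

## Compound list

1 | geranyl acetate, (2E)-3,7-dimethylocta-2,6-dien-1-yl acetate | CC(=O)OC/C=C(\C)CCC=C(C)C | starting material
2 | (2E)-5-[(2S)-3,3-dimethyloxiran-2-yl]-3-methylpent-2-en-1-yl acetate | CC1(C)O[C@H]1CC/C(C)=C/COC(C)=O | intermediate
3 | (2E,6R)-6-bromo-7-hydroxy-3,7-dimethyloct-2-en-1-yl acetate | OC(C)(C)[C@H](Br)CC/C(C)=C/COC(C)=O | intermediate
4 | 4-hydroxybenzoic acid | OC(=O)c1ccc(O)cc1 | starting material
5 | 4-[(triisopropylsilyl)oxy]benzoic acid | CC(C)[Si](C(C)C)(C(C)C)Oc1ccc(cc1)C(O)=O | intermediate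
6 | 4-[(triisopropylsilyl)oxy]benzoic anhydride | CC(C)[Si](C(C)C)(C(C)C)Oc1ccc(cc1)C(=O)OC(=O)c1ccc(O[Si](C(C)C)(C(C)C)C(C)C)cc1 | intermediate
7 | (3R,6E)-8-acetoxy-3-bromo-2,6-dimethyloct-6-en-2-yl 4-[(triisopropylsilyl)oxy]benzoate | CC(C)[Si](C(C)C)(C(C)C)Oc1ccc(cc1)C(=O)OC(C)(C)[C@H](Br)CC/C(C)=C/COC(C)=O | intermediate
8 | 2-methylcyclohexane-1,3-dione | CC1C(=O)CCCC1=O | starting material
9 | (3R,6E)-3-bromo-2,6-dimethyl-8-(1-methyl-2,6-dioxocyclohexyl)oct-6-en-2-yl 4-(TIPSO)benzoate | CC(C)[Si](C(C)C)(C(C)C)Oc1ccc(cc1)C(=O)OC(C)(C)[C@H](Br)CC/C(C)=C/CC1(C)C(=O)CCCC1=O | intermediate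
10 | (3R,6E)-3-bromo-8-[(1R,2R)-2-hydroxy-1-methyl-6-oxocyclohexyl]-2,6-dimethyloct-6-en-2-yl 4-(TIPSO)benzoate (OH cis to side chain) | CC(C)[Si](C(C)C)(C(C)C)Oc1ccc(cc1)C(=O)OC(C)(C)[C@H](Br)CC/C(C)=C/C[C@]1(C)[C@H](O)CCCC1=O | intermediate
11 | (3R,6E)-3-bromo-8-[(1S,2S)-2-bromo-1-methyl-6-oxocyclohexyl]-2,6-dimethyloct-6-en-2-yl 4-(TIPSO)benzoate (ring Br cis to ring Me) | CC(C)[Si](C(C)C)(C(C)C)Oc1ccc(cc1)C(=O)OC(C)(C)[C@H](Br)CC/C(C)=C/C[C@]1(C)[C@@H](Br)CCCC1=O | intermediate
12 | (3R,6E)-3-bromo-8-[(1S,2S)-2-bromo-1,5-dimethyl-6-oxocyclohexyl]-2,6-dimethyloct-6-en-2-yl 4-(TIPSO)benzoate (C5 epimers) | CC(C)[Si](C(C)C)(C(C)C)Oc1ccc(cc1)C(=O)OC(C)(C)[C@H](Br)CC/C(C)=C/C[C@]1(C)[C@@H](Br)CCC(C)C1=O | intermediate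
13 | (3R,6E)-3-bromo-8-[(1S,6S)-6-bromo-1,3-dimethyl-2-(trifluoromethylsulfonyloxy)cyclohex-2-en-1-yl]-2,6-dimethyloct-6-en-2-yl 4-(TIPSO)benzoate | CC(C)[Si](C(C)C)(C(C)C)Oc1ccc(cc1)C(=O)OC(C)(C)[C@H](Br)CC/C(C)=C/C[C@]1(C)[C@@H](Br)CCC(C)=C1OS(=O)(=O)C(F)(F)F | intermediate
14 | (3R)-3-bromo-5-[(2S,3S)-3-{[(1S,6S)-6-bromo-1,3-dimethyl-2-(trifluoromethylsulfonyloxy)cyclohex-2-en-1-yl]methyl}-2-methyloxiran-2-yl]-2-methylpentan-2-yl 4-(TIPSO)benzoate | CC(C)[Si](C(C)C)(C(C)C)Oc1ccc(cc1)C(=O)OC(C)(C)[C@H](Br)CC[C@]2(C)O[C@H]2C[C@]1(C)[C@@H](Br)CCC(C)=C1OS(=O)(=O)C(F)(F)F | intermediate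
15 | as 14 with 2-formyl in place of the triflate: (3R)-3-bromo-5-[(2S,3S)-3-{[(1S,6S)-6-bromo-2-formyl-1,3-dimethylcyclohex-2-en-1-yl]methyl}-2-methyloxiran-2-yl]-2-methylpentan-2-yl 4-(TIPSO)benzoate | CC(C)[Si](C(C)C)(C(C)C)Oc1ccc(cc1)C(=O)OC(C)(C)[C@H](Br)CC[C@]2(C)O[C@H]2C[C@]1(C)[C@@H](Br)CCC(C)=C1C=O | intermediate
16 | as 15 with 2-(hydroxymethyl): (3R)-3-bromo-5-[(2S,3S)-3-{[(1S,6S)-6-bromo-2-(hydroxymethyl)-1,3-dimethylcyclohex-2-en-1-yl]methyl}-2-methyloxiran-2-yl]-2-methylpentan-2-yl 4-(TIPSO)benzoate | CC(C)[Si](C(C)C)(C(C)C)Oc1ccc(cc1)C(=O)OC(C)(C)[C@H](Br)CC[C@]2(C)O[C@H]2C[C@]1(C)[C@@H](Br)CCC(C)=C1CO | intermediate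
17 | (3R)-3-bromo-5-[(2S,3S)-3-{[(1S,6S)-6-bromo-2-(hydroxymethyl)-1,3-dimethylcyclohex-2-en-1-yl]methyl}-2-methyloxiran-2-yl]-2-methylpentan-2-yl 4-hydroxybenzoate | Oc1ccc(cc1)C(=O)OC(C)(C)[C@H](Br)CC[C@]2(C)O[C@H]2C[C@]1(C)[C@@H](Br)CCC(C)=C1CO | intermediate
18 | (3R)-3-bromo-5-[(2S,3S)-3-{[(1S,6S)-6-bromo-2-(bromomethyl)-1,3-dimethylcyclohex-2-en-1-yl]methyl}-2-methyloxiran-2-yl]-2-methylpentan-2-yl 4-hydroxybenzoate | Oc1ccc(cc1)C(=O)OC(C)(C)[C@H](Br)CC[C@]2(C)O[C@H]2C[C@]1(C)[C@@H](Br)CCC(C)=C1CBr | intermediate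
19 | CID46880797, (6S,7S,9S,10S,13R)-macrolide (15-membered meta-bridged 4-hydroxybenzoate lactone; bromocyclohexene with Br cis to C7-Me; trans-epoxide) | CC1=C2Cc3cc(ccc3O)C(=O)OC(C)(C)[C@H](Br)CC[C@]3(C)O[C@H]3C[C@]2(C)[C@@H](Br)CC1 | target

## Summary

Total steps: 16. Longest linear sequence: 14 (steps 1, 2, 5–16 from geranyl acetate).

Steps most likely to fail:

1. **Step 16 (proposed new macrocyclisation).** Risks are O-alkylation to the 17-membered ether and aggregate-driven oligomerisation. Fallback (known chemistry, different bond): close the ring at C1–C2 by Pd-catalysed Negishi benzyl–alkenyl coupling. This means using a 3-(silyloxymethyl)-4-(TIPSO)benzoic anhydride in step 5, converting CH2OSi → CH2Br → ArCH2ZnBr (Zn, LiCl) after step 11, coupling with the enol triflate (Pd/SPhos, high dilution), then TBAF.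
2. **Step 8 (invertive Appel at the neopentylic C6).** Risks are elimination, rearrangement or retention. Fallback: abandon substitution and create C6–Br and C7 in one anti addition by bromonium-induced (BDSB) 6-endo cyclisation of an acyclic (E)-alkenyl β-keto ester, which forces Br cis to the C7 methyl. The ketone then becomes the C2=C3(Me) unit via enol triflate/methyl coupling, the ester becomes C1, and ring diastereomers are separated against the enantiopure side chain.
3. **Step 5 (acylation of the tertiary β-bromo alcohol, with the regiochemistry of step 2 behind it).** Fallback: make the C14–O ester and C13–Br in one step by Markovnikov bromo-acyloxylation of geranyl acetate with NBS and acid 5. This replaces steps 1, 2, 4 and 5 but is racemic at C13, so the C13 epimers are separated after the CBS step.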